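## Analysis of the target

Euglobal G3 (21) is a spiro[chroman-2,2'-pinane]: a 5,7-dihydroxychroman (O1, spiro C2, C3, C4, C4a, C5–C8, C8a) whose C2 is also C2' of a 6,6-dimethylbicyclo[3.1.1]heptane (primed numbers, "pinane"). The benzene ring is fully substituted: a phloroglucinol core (O1, O5, O7) with an isovaleryl group on C6 and a formyl group on C8. There are three stereocentres. The bridgeheads C1' and C5' are fixed by the bicycle and come from the terpene. At the spiro carbon, O1 lies on the face of the pinane six-membered ring opposite the gem-dimethyl bridge and C3 on the side of that bridge (2R,1'R,5'S). Sensitive points are the tertiary alkyl aryl ether at a strained carbon (ionisation gives a pinanyl cation that rearranges or opens the cyclobutane), the aryl aldehyde and the very electron-rich ring. The real difficulty is positional: C6 and C8 differ only in which neighbouring oxygen is the ring ether, so acylation of a 5,7-dioxygenated chroman has no built-in reason to prefer one of them. The route rests on the ortho relationship of the C6 acyl carbon and the C7 hydroxyl oxygen: both can be delivered together as the carbon and oxygen ends of a nitrile oxide added across a C6≡C7 aryne, the fused isoxazole being a masked ortho-hydroxyaryl ketone. After that, C8 is the only open ring carbon and takes the formyl group without a choice.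

## Retrosynthetic reasoning

21 ⇒ 20. The C8–CHO bond is cut first. In 20 every other ring position is occupied, so electrophilic formylation cannot go to the wrong carbon, and placing it last keeps the aldehyde out of all organometallic and reductive steps.

20 ⇒ 18. The ketone on C6 and the hydroxyl on C7 are traced back to the C=N and N–O bonds of a fused isoxazole, and the C5 hydroxyl to its methoxymethyl ether. Forward, reductive N–O cleavage gives imine 19, and one treatment with aqueous acid must then free the ketone and remove the acetal.

18 ⇒ 12 + 15 (key disconnection). Cutting C6–C(acyl) and C7–O of the isoxazole leads to aryne 16 and nitrile oxide 17, that is to their stable precursors 12 and 15. The cut is made here because it creates the acyl/hydroxyl pair in one event, with the orientation steered by the oxygen substituent already on C5, and with the acyl carbonyl still masked. The forward reaction must generate both partners at matched rates and join oxygen to C7 and carbon to C6.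

15 ⇒ 14 ⇒ 13. The chlorooxime goes back through the oxime to the aldehyde in two routine operations.

12 ⇒ 11 ⇒ 10. The triflate oxygen is the original C7 phenol. It is carried as a benzyl ether through the organolithium step and released by hydrogenolysis, which is neutral and therefore safe for the electron-rich aryl–silicon bond.

10 ⇒ 7 (via 8 and 9). The C6–Si bond is traced to a C6–Br bond: silylation of O5, halogen–lithium exchange, 1,3-shift of silicon from O5 to C6, then alkylation of the O5 phenoxide. Silicon ends up on exactly the carbon that carried bromine, and the C5 ether that later steers the aryne is installed in the same flask. A directed metalation without the halogen would have to choose between C6 and C8, both of which lie between two oxygens, so it is kept only as a reserve.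

7 ⇒ 5 (via 6). The C4 methylene is traced to the C4 carbonyl. That carbonyl is needed earlier for ring construction and for telling O5 from O7 and C6 from C8; once it has done this it is removed, using the free O5–H as the handle.

5 ⇒ 4 ⇒ 3. The C6–Br and O7–benzyl bonds are cut. In 3 and 4 the O5–H is locked in a hydrogen bond to the C4 carbonyl, so only O7 is alkylated, and the chelate polarises the ring so that bromine is expected ortho to the chelated hydroxyl, at C6.

3 ⇒ 1 + 2. The C3–C2 bond (aldol-type condensation) and the O1–C2 bond (conjugate addition) are cut, giving two commercial materials. The forward reaction must set the spiro centre: the phenol oxygen has to add to the exocyclic enone from the face away from the gem-dimethyl bridge.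

## Alternatives that were turned down

Alternative 1: The pyran ring is cut at C4–C4a and O1–C2, leading to the phenolic aldehyde A1 and the enal A2, made from 2 by two-carbon homologation.
- Forward key step: an amine salt condenses A2 at the ring carbon of A1 next to a hydroxyl, water is lost to give a quinone-methide-type dienone, and oxa-6π electrocyclisation closes the 2H-chromene A3. A3 already carries the C8 formyl group and a differentiated O5/O7 pair.
- For: convergent and short (about five steps after hydrogenation of C3=C4 with loss of benzyl and acylation of C6, then the only free position). The aldehyde never has to be introduced on a crowded ring. On step economy it is clearly better than the chosen route.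
- Against: the spiro centre forms in a thermally reversible electrocyclisation of a flat dienone, so its configuration is set by an epimer equilibrium and not by a kinetic approach to one face. A2 is a β,β-disubstituted enal and a poor partner for the first condensation. The isovaleryl group must finally be placed by Friedel–Crafts or Fries chemistry, with a strong Lewis acid on a ring deactivated by the formyl group and attached to the acid-sensitive tertiary ether.
- Comparison: the chosen route is longer, but it brings in the acyl carbon under fluoride at room temperature. Its only Lewis-acid step is a short, cold formylation of a much more reactive ring.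

Alternative 2: The benzene ring itself is cut at C5–C6, leading to the spiro-fused 2-pyranone A4, in which C5 is a lactone carbonyl and C7 carries a 4-methyl-2-oxopentyl chain.
- Forward key step: a magnesium alkoxide in the corresponding alcohol opens the lactone to an ester; the central carbon of the resulting β-diketone (the future C6) acylates that ester in a Claisen-type closure, and enolisation gives A5, which is the same compound as 20.
- For: the acyl group and both phenols arise together, with no positional choice on an aromatic ring. The sequence is short (three-component hetero-Diels–Alder assembly of the pyranopyranone, side-chain acylation, ring transformation, the same final formylation) and follows the polyketide origin of the ring. On step count and on certainty of the acyl position it is stronger than the chosen route.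
- Against: the assembly of A4 passes through an alkylidene pyrandione in which either carbonyl oxygen can act as the diene terminus, so linear and angular ring fusions compete. After lactone opening the ester is a β-alkoxyacrylate and a weak electrophile, so the Claisen closure must compete with aldol closure of C8 onto the side-chain ketone and with retro-Claisen loss of the isovaleryl unit. The side-chain acylation needs a dianion on a base-sensitive lactone.
- Comparison: the chosen route gives up brevity. In exchange each bond formation is an established aromatic or cycloaddition reaction on an isolable intermediate, and each positional decision (C6 by bromination, O7/C6 by the aryne orientation) can be checked before the next step.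

Alternative 3: The O1–C2 bond is cut in a precursor with an extra carbonyl on the pinane, the enone A6, in which a 2-(2-hydroxyaryl)ethyl chain sits on the β-carbon of a bicyclic enone.
- Forward key step: base forms the phenoxide, which adds to the β-carbon (6-exo-trig) from the face away from the gem-dimethyl bridge to give the spiro ketone A7.
- For: the spiro centre is formed by addition to a rigid, strongly face-differentiated enone. On kinetic control of the spiro configuration it is at least as good as, and probably better than, the condensation used in the chosen route.
- Against: A7 is a β-aryloxy ketone and can revert by E1cB elimination under the basic conditions that form it or process it further. The C4' carbonyl is not in the target, and its removal needs hot base or thioacetal formation with a Lewis acid, both of which threaten this β-aryloxy ketone. Most important, the approach does nothing for the aromatic ring: in A7 both phenol oxygens carry the same group and C6 and C8 are still to be told apart.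
- Comparison: the chosen route also has to erase a carbonyl (C4), but that carbonyl pays for itself by differentiating O5 from O7 and C6 from C8, and the key step is spent on the acyl/hydroxyl placement that Alternative 3 leaves open.

Key step: step 10

Remark on the chemistry: oxime 14 is an E/Z mixture and chlorooxime 15 is used crude; both oxime isomers converge on the same nitrile oxide 17, so this geometry is not controlled.

## Route

Step 1
Reactants: 1 2',4',6'-trihydroxyacetophenone; 2 (+)-nopinone, (1R,5S)-6,6-dimethylbicyclo[3.1.1]heptan-2-one
Product: 3 (2R,1'R,5'S)-5,7-dihydroxy spiro[chroman-2,2'-pinan]-4-one (O1 anti to the gem-dimethyl bridge)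
Conditions: pyrrolidine, EtOH, reflux
Reagents that add atoms: none
Why: Kabbe condensation: the pyrrolidine enamine/iminium pair joins the acetyl carbon to the ketone carbon and the ortho-phenol closes the pyranone by 6-endo-trig oxa-Michael addition to the exocyclic enone. The oxygen should add to C2' from the face opposite the gem-dimethyl bridge, which sets the spiro centre as in the target.

Step 2
Reactants: 3 (2R,1'R,5'S)-5,7-dihydroxy spiro[chroman-2,2'-pinan]-4-one
Product: 4 7-benzyloxy-5-hydroxy spiro[chroman-2,2'-pinan]-4-one
Conditions: BnBr, K2CO3, DMF, rt
Reagents that add atoms: benzyl bromide, BrCc1ccccc1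
Why: Williamson etherification; the O5–H is tied up in a hydrogen bond to the C4 carbonyl and is far less acidic, so only O7 should be alkylated. Room temperature avoids retro-Michael opening of the pyranone.

Step 3
Reactants: 4 7-benzyloxy-5-hydroxy spiro[chroman-2,2'-pinan]-4-one
Product: 5 7-benzyloxy-6-bromo-5-hydroxy spiro[chroman-2,2'-pinan]-4-one
Conditions: NBS, MeCN, 0 °C, dark
Reagents that add atoms: N-bromosuccinimide, O=C1CCC(=O)N1Br
Why: Electrophilic aromatic bromination; bond fixation in the hydrogen-bonded chelate makes C5–C6 the enol-like bond, so bromine is expected ortho to the chelated hydroxyl (C6) and not at C8 between the two ether oxygens, the pattern known for 2-hydroxy-4,6-dialkoxyaryl ketones.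

Step 4
Reactants: 5 7-benzyloxy-6-bromo-5-hydroxy spiro[chroman-2,2'-pinan]-4-one
Product: 7 7-benzyloxy-6-bromo spiro[chroman-2,2'-pinan]-5-ol, via aryl ethyl carbonate 6 (not isolated)
Conditions: ClCO2Et, Et3N, THF, 0 °C; then NaBH4, H2O/THF, 0 °C to rt
Reagents that add atoms: none
Why: Reductive deoxygenation of an ortho-acylphenol through its aryl carbonate: hydride reduces C4=O, the alkoxide takes over the carbonate and is expelled to give an ortho-quinone methide, and a second hydride adds at C4. Aryl bromide, benzyl ether and spiro ether are inert to NaBH4, and with the carbonyl gone the spiro centre can no longer epimerise by retro-Michael opening.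

Step 5
Reactants: 7 7-benzyloxy-6-bromo spiro[chroman-2,2'-pinan]-5-ol
Product: 10 7-benzyloxy-5-(methoxymethoxy)-6-(trimethylsilyl) spiro[chroman-2,2'-pinane], via silyl ether 8 (not isolated), via lithium phenoxide 9 (not isolated)
Conditions: (Me3Si)2NH, THF, reflux, evaporate; n-BuLi, THF, −78 °C; MOMCl, −78 °C to rt
Reagents that add atoms: hexamethyldisilazane, C[Si](C)(C)N[Si](C)(C)C; chloromethyl methyl ether, COCCl
Why: O-silylation, bromine–lithium exchange and retro-Brook rearrangement (1,3 O-to-C silyl shift) place Me3Si on the carbon that carried bromine, and the lithium phenoxide is then O-alkylated in the same flask. This is the standard entry to ortho-silylphenols with the usual triflating quench replaced by an alkyl chloride.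

Step 6
Reactants: 10 7-benzyloxy-5-(methoxymethoxy)-6-(trimethylsilyl) spiro[chroman-2,2'-pinane]
Product: 11 5-(methoxymethoxy)-6-(trimethylsilyl) spiro[chroman-2,2'-pinan]-7-ol
Conditions: H2 (1 atm), 10% Pd/C, EtOAc, rt
Reagents that add atoms: none
Why: Catalytic hydrogenolysis of a benzyl aryl ether; the neutral conditions spare the acid-labile aryl–silicon bond, the acetal and the strained bicycle.

Step 7
Reactants: 11 5-(methoxymethoxy)-6-(trimethylsilyl) spiro[chroman-2,2'-pinan]-7-ol
Product: 12 5-(methoxymethoxy)-6-(trimethylsilyl) spiro[chroman-2,2'-pinan]-7-yl trifluoromethanesulfonate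
Conditions: PhNTf2, Cs2CO3, MeCN, rt
Reagents that add atoms: N-phenylbis(trifluoromethanesulfonimide), O=S(=O)(N(c1ccccc1)S(=O)(=O)C(F)(F)F)C(F)(F)F
Why: Phenol triflation with a mild triflyl donor under basic conditions, which avoids ipso-protodesilylation of the electron-rich arylsilane.

Step 8
Reactants: 13 isovaleraldehyde (3-methylbutanal)
Product: 14 3-methylbutanal oxime (E/Z mixture)
Conditions: NH2OH·HCl, NaOAc, EtOH/H2O, rt
Reagents that add atoms: hydroxylamine hydrochloride, NO.Cl
Why: Oxime formation by condensation of an aldehyde with hydroxylamine.

Step 9
Reactants: 14 3-methylbutanal oxime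
Product: 15 (Z)-N-hydroxy-3-methylbutanimidoyl chloride
Conditions: NCS, DMF, rt; used crude
Reagents that add atoms: N-chlorosuccinimide, O=C1CCC(=O)N1Cl
Why: Chlorination of an aldoxime at carbon gives the hydroximoyl chloride, the standard nitrile oxide precursor; aliphatic members are not stored.

Step 10
Reactants: 12 5-(methoxymethoxy)-6-(trimethylsilyl) spiro[chroman-2,2'-pinan]-7-yl trifluoromethanesulfonate; 15 (Z)-N-hydroxy-3-methylbutanimidoyl chloride
Product: 18 3-isobutyl-1,2-benzisoxazole fused across C6–C7 of 5-(methoxymethoxy) spiro[chroman-2,2'-pinane] (isoxazole O on C7; isoxazole C3 on C6), via aryne 16 (not isolated), via nitrile oxide 17 (not isolated)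
Conditions: CsF, MeCN, rt, slow addition of 15
Reagents that add atoms: none
Why: Fluoride attacks silicon of 12 and triflate leaves from the neighbouring carbon to give aryne 16, while the same base dehydrochlorinates 15 to nitrile oxide 17; the two combine in a concerted, asynchronous [3+2] dipolar cycloaddition, the known aryne–nitrile oxide route to 1,2-benzisoxazoles. The isoxazole ring is closed intermolecularly by forming C6–C and C7–O in one cycloaddition in the plane of the aryne π bond, so no Baldwin-type closure is involved and no stereocentre is created; the spiro centre and bridgeheads are remote and untouched. The selectivity needed is orientational: oxygen to C7, carbon to C6. The σ-withdrawing OMOM group on C5 distorts the aryne so that C7 is the flatter, more electrophilic end and C6 the end that best carries developing negative charge, and the more nucleophilic oxygen end of the dipole should therefore bond first to C7, as is general for 3-alkoxyarynes. Working against this are the steric cost of bringing the isobutyl-bearing carbon next to OMOM and the weak opposite bias of O1 (para to C6), so the preference is expected to be useful but not absolute, and any regioisomer would be removed here by chromatography. Slow addition of 15 keeps the nitrile oxide concentration low so that dimerisation to the furoxan does not outrun aryne formation. Compound 12 has no free OH or NH that could intercept the aryne.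

Step 11
Reactants: 18 isoxazole-fused 5-(methoxymethoxy) spiro[chroman-2,2'-pinane]
Product: 20 5,7-dihydroxy-6-(3-methylbutanoyl) spiro[chroman-2,2'-pinane], via ketimine 19 (not isolated)
Conditions: Mo(CO)6, MeCN/H2O, 80 °C; then 1 M aq. HCl, THF, 40 °C
Reagents that add atoms: water, O
Why: Mo(CO)6-mediated reductive cleavage of the isoxazole N–O bond gives the hydrogen-bonded ortho-hydroxyaryl N–H ketimine; dilute aqueous acid then hydrolyses it to the ketone and cleaves the acetal, which is activated by the new ortho carbonyl. No hydride source is present, so the imine is not reduced.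

Step 12
Reactants: 20 5,7-dihydroxy-6-(3-methylbutanoyl) spiro[chroman-2,2'-pinane]
Product: 21 euglobal G3, (2R,1'R,5'S)-5,7-dihydroxy-6-(3-methylbutanoyl) spiro[chroman-2,2'-pinane]-8-carbaldehyde
Conditions: Cl2CHOMe, TiCl4, CH2Cl2, −40 to 0 °C; then ice-water
Reagents that add atoms: dichloromethyl methyl ether, COC(Cl)Cl; water, O
Why: Rieche formylation: the titanium-bound phenoxide directs the chloro(methoxy)methyl cation to C8, the only unsubstituted ring carbon (ortho to O7 and O1, para to O5), and aqueous work-up hydrolyses the α-chloro ether to the aldehyde. The reaction is run cold and briefly to keep the tertiary spiro ether intact.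

## Compound list

1 | 2',4',6'-trihydroxyacetophenone | CC(=O)c1c(O)cc(O)cc1O | starting material
2 | (+)-nopinone, (1R,5S)-6,6-dimethylbicyclo[3.1.1]heptan-2-one | O=C1CC[C@H]2C[C@@H]1C2(C)C | starting material
3 | (2R,1'R,5'S)-5,7-dihydroxy spiro[chroman-2,2'-pinan]-4-one | O=C1C[C@@]2(CC[C@H]3C[C@@H]2C3(C)C)Oc2cc(O)cc(O)c12 | intermediate
4 | 7-benzyloxy-5-hydroxy spiro[chroman-2,2'-pinan]-4-one | O=C1C[C@@]2(CC[C@H]3C[C@@H]2C3(C)C)Oc2cc(OCc3ccccc3)cc(O)c12 | intermediate
5 | 7-benzyloxy-6-bromo-5-hydroxy spiro[chroman-2,2'-pinan]-4-one | O=C1C[C@@]2(CC[C@H]3C[C@@H]2C3(C)C)Oc2cc(OCc3ccccc3)c(Br)c(O)c12 | intermediate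
6 | 7-benzyloxy-6-bromo-4-oxo spiro[chroman-2,2'-pinan]-5-yl ethyl carbonate | O=C1C[C@@]2(CC[C@H]3C[C@@H]2C3(C)C)Oc2cc(OCc3ccccc3)c(Br)c(OC(=O)OCC)c12 | intermediate (not isolated)
7 | 7-benzyloxy-6-bromo spiro[chroman-2,2'-pinan]-5-ol | Oc1c(Br)c(OCc2ccccc2)cc2c1CC[C@@]1(CC[C@H]3C[C@@H]1C3(C)C)O2 | intermediate
8 | 7-benzyloxy-6-bromo-5-(trimethylsilyloxy) spiro[chroman-2,2'-pinane] | C[Si](C)(C)Oc1c(Br)c(OCc2ccccc2)cc2c1CC[C@@]1(CC[C@H]3C[C@@H]1C3(C)C)O2 | intermediate (not isolated)
9 | lithium 7-benzyloxy-6-(trimethylsilyl) spiro[chroman-2,2'-pinan]-5-olate | [Li]Oc1c([Si](C)(C)C)c(OCc2ccccc2)cc2c1CC[C@@]1(CC[C@H]3C[C@@H]1C3(C)C)O2 | intermediate (not isolated)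
10 | 7-benzyloxy-5-(methoxymethoxy)-6-(trimethylsilyl) spiro[chroman-2,2'-pinane] | COCOc1c([Si](C)(C)C)c(OCc2ccccc2)cc2c1CC[C@@]1(CC[C@H]3C[C@@H]1C3(C)C)O2 | intermediate
11 | 5-(methoxymethoxy)-6-(trimethylsilyl) spiro[chroman-2,2'-pinan]-7-ol | COCOc1c([Si](C)(C)C)c(O)cc2c1CC[C@@]1(CC[C@H]3C[C@@H]1C3(C)C)O2 | intermediate
12 | 5-(methoxymethoxy)-6-(trimethylsilyl) spiro[chroman-2,2'-pinan]-7-yl trifluoromethanesulfonate | COCOc1c([Si](C)(C)C)c(OS(=O)(=O)C(F)(F)F)cc2c1CC[C@@]1(CC[C@H]3C[C@@H]1C3(C)C)O2 | intermediate
13 | isovaleraldehyde (3-methylbutanal) | CC(C)CC=O | starting material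
14 | 3-methylbutanal oxime (E/Z mixture) | CC(C)CC=NO | intermediate
15 | (Z)-N-hydroxy-3-methylbutanimidoyl chloride | CC(C)C/C(Cl)=N/O | intermediate
16 | 6,7-didehydro-5-(methoxymethoxy) spiro[chroman-2,2'-pinane] (aryne) | COCOC1=C2CC[C@@]3(CC[C@H]4C[C@@H]3C4(C)C)OC2=CC#C1 | intermediate (not isolated)
17 | 3-methylbutanenitrile oxide | CC(C)CC#[N+][O-] | intermediate (not isolated)
18 | 3-isobutyl-1,2-benzisoxazole fused across C6–C7 of 5-(methoxymethoxy) spiro[chroman-2,2'-pinane] (isoxazole O on C7) | CC(C)Cc1noc2cc3c(c(OCOC)c12)CC[C@@]1(CC[C@H]2C[C@@H]1C2(C)C)O3 | intermediate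
19 | 7-hydroxy-6-(1-imino-3-methylbutyl)-5-(methoxymethoxy) spiro[chroman-2,2'-pinane] | CC(C)CC(=N)c1c(O)cc2c(c1OCOC)CC[C@@]1(CC[C@H]3C[C@@H]1C3(C)C)O2 | intermediate (not isolated)
20 | 5,7-dihydroxy-6-(3-methylbutanoyl) spiro[chroman-2,2'-pinane] | CC(C)CC(=O)c1c(O)cc2c(c1O)CC[C@@]1(CC[C@H]3C[C@@H]1C3(C)C)O2 | intermediate
21 | euglobal G3, (2R,1'R,5'S)-5,7-dihydroxy-6-(3-methylbutanoyl) spiro[chroman-2,2'-pinane]-8-carbaldehyde | CC(C)CC(=O)c1c(O)c(C=O)c2c(c1O)CC[C@@]1(CC[C@H]3C[C@@H]1C3(C)C)O2 | target

## Step count and risks

Total step count: 12. Longest linear sequence: 10 steps (steps 1–7 and 10–12, from 1 and 2); steps 8 and 9 are the two-step side branch to 15.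

Least certain steps:

Step 10 (key step). What may go wrong: loss of orientational control, because the bond from the isobutyl-bearing carbon must form next to the OMOM group and this steric cost opposes the electronic bias of the distorted aryne. In addition, nitrile oxide 17 may be lost by dimerisation, or 12 may be protodesilylated by the hydrogen fluoride released from 15, if aryne formation lags behind nitrile oxide formation. Fallback (organolithium acylation in place of the cycloaddition), from 7 to 20: 7 is converted with MOMCl and i-Pr2NEt into 7-benzyloxy-6-bromo-5-(methoxymethoxy) spiro[chroman-2,2'-pinane] F1. Bromine–lithium exchange (n-BuLi, THF, −78 °C) and addition to 13 give the carbinol F2 as a mixture of epimers at the carbinol carbon, which is of no consequence. Dess–Martin oxidation gives the aryl ketone F3, hydrogenolysis (H2, Pd/C) frees O7 to give F4, and dilute aqueous HCl in THF removes the acetal to give 20. Position C6 is then fixed by the bromine alone and step 12 is unchanged.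

Step 1. What may go wrong: incomplete condensation, since the triphenol is largely present as its pyrrolidinium phenoxide and 2 is a hindered ketone, and erosion of the spiro configuration by reversible ring opening under the amine conditions, which would let the material drift towards the epimer with O1 on the side of the gem-dimethyl bridge. Fallback (hetero-Diels–Alder construction of the chroman in place of condensation and conjugate addition), from 2 to 7: Wittig methylenation of 2 (Ph3P=CH2) gives (−)-β-pinene F5, which is also an article of commerce. The known 4-(benzyloxy)-2,6-dihydroxybenzaldehyde F6 is reduced with NaBH4 to the benzylic alcohol F7, which is used at once; on heating with an excess of F5 it loses water to the ortho-quinone methide F8. This is trapped in an inverse-demand hetero-Diels–Alder reaction on the alkene face away from the gem-dimethyl bridge to give 7-benzyloxy spiro[chroman-2,2'-pinan]-5-ol F9, with the spiro centre set irreversibly and C4 already a methylene; because F7 is symmetric, either hydroxyl gives the same adduct. Bromination of F9 with NBS and a catalytic secondary amine, which delivers bromine ortho to the free hydroxyl through a hydrogen-bonded N-bromoamine, then gives 7. This path gives up the chelate control of step 3, which is why it is the reserve.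

Step 3. What may go wrong: bromination at C8 or twofold bromination, since both open ring positions are activated by three oxygens and the preference for C6 rests on the chelate alone. Fallback (directed ortho-metalation in place of electrophilic substitution), from 3 to 11: O7-selective carbamoylation of 3 (Et2NCOCl, K2CO3, MeCN) gives the 7-diethylcarbamate F10. The deoxygenation of step 4 (ClCO2Et, Et3N; then NaBH4) gives the chroman-5-ol F11, and MOMCl with i-Pr2NEt gives the acetal F12. Lithiation with s-BuLi and TMEDA at −78 °C followed by Me3SiCl should silylate C6, the position between the carbamate and the chelating acetal arm on O5, to give F13, and LiAlH4 in THF cleaves the carbamate to 11. In this path C6 is chosen over C8 (which lies between the carbamate and O1) by the cooperation of two directing groups, a weaker guarantee than a halogen, so the result would have to be checked before going on.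

Step 12. What may go wrong: Lewis-acid ionisation of the tertiary C2–O1 bond, with rearrangement or cyclobutane opening of the pinanyl cation, or deactivation of the ring by the titanium chelate of the β-hydroxy ketone so that formylation stalls. Fallback (phenoxide-directed hydroxymethylation and oxidation in place of electrophilic formylation), from 20 to 21: the magnesium phenoxide of 20 (MgCl2, Et3N, MeCN) is heated with paraformaldehyde. Coordinated formaldehyde is delivered ortho to O7, the only open position, and the resulting benzylic magnesium alkoxide transfers hydride to a second formaldehyde to give 21 directly, with no strong Lewis acid and no new isolated compound.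

## Further compounds

F1 | step 10 | 7-benzyloxy-6-bromo-5-(methoxymethoxy) spiro[chroman-2,2'-pinane] | COCOc1c(Br)c(OCc2ccccc2)cc2c1CC[C@@]1(CC[C@H]3C[C@@H]1C3(C)C)O2
F2 | step 10 | 1-[7-benzyloxy-5-(methoxymethoxy) spiro[chroman-2,2'-pinan]-6-yl]-3-methylbutan-1-ol (carbinol epimers) | CC(C)CC(O)c1c(OCc2ccccc2)cc2c(c1OCOC)CC[C@@]1(CC[C@H]3C[C@@H]1C3(C)C)O2
F3 | step 10 | 7-benzyloxy-5-(methoxymethoxy)-6-(3-methylbutanoyl) spiro[chroman-2,2'-pinane] | CC(C)CC(=O)c1c(OCc2ccccc2)cc2c(c1OCOC)CC[C@@]1(CC[C@H]3C[C@@H]1C3(C)C)O2
F4 | step 10 | 7-hydroxy-5-(methoxymethoxy)-6-(3-methylbutanoyl) spiro[chroman-2,2'-pinane] | CC(C)CC(=O)c1c(O)cc2c(c1OCOC)CC[C@@]1(CC[C@H]3C[C@@H]1C3(C)C)O2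
F5 | step 1 | (−)-β-pinene | C=C1CC[C@H]2C[C@@H]1C2(C)C
F6 | step 1 | 4-(benzyloxy)-2,6-dihydroxybenzaldehyde | O=Cc1c(O)cc(OCc2ccccc2)cc1O
F7 | step 1 | 5-(benzyloxy)-2-(hydroxymethyl)benzene-1,3-diol | OCc1c(O)cc(OCc2ccccc2)cc1O
F8 | step 1 | 5-(benzyloxy)-3-hydroxy-6-methylidenecyclohexa-2,4-dien-1-one (ortho-quinone methide) | C=C1C(=O)C=C(OCc2ccccc2)C=C1O
F9 | step 1 | 7-benzyloxy spiro[chroman-2,2'-pinan]-5-ol | Oc1cc(OCc2ccccc2)cc2c1CC[C@@]1(CC[C@H]3C[C@@H]1C3(C)C)O2
F10 | step 3 | 5-hydroxy-4-oxo spiro[chroman-2,2'-pinan]-7-yl N,N-diethylcarbamate | O=C1C[C@@]2(CC[C@H]3C[C@@H]2C3(C)C)Oc2cc(OC(=O)N(CC)CC)cc(O)c12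
F11 | step 3 | 5-hydroxy spiro[chroman-2,2'-pinan]-7-yl N,N-diethylcarbamate | Oc1cc(OC(=O)N(CC)CC)cc2c1CC[C@@]1(CC[C@H]3C[C@@H]1C3(C)C)O2
F12 | step 3 | 5-(methoxymethoxy) spiro[chroman-2,2'-pinan]-7-yl N,N-diethylcarbamate | COCOc1cc(OC(=O)N(CC)CC)cc2c1CC[C@@]1(CC[C@H]3C[C@@H]1C3(C)C)O2
F13 | step 3 | 5-(methoxymethoxy)-6-(trimethylsilyl) spiro[chroman-2,2'-pinan]-7-yl N,N-diethylcarbamate | COCOc1c([Si](C)(C)C)c(OC(=O)N(CC)CC)cc2c1CC[C@@]1(CC[C@H]3C[C@@H]1C3(C)C)O2
F0 | step 12 | none | none
A1 | alternative 1 | 4-(benzyloxy)-2,6-dihydroxybenzaldehyde | O=Cc1c(O)cc(OCc2ccccc2)cc1O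
A2 | alternative 1 | (6,6-dimethylbicyclo[3.1.1]heptan-2-ylidene)acetaldehyde derived from 2 | O=CC=C1CC[C@H]2C[C@@H]1C2(C)C
A3 | alternative 1 | 5-benzyloxy-7-hydroxy spiro[2H-chromene-2,2'-pinane]-8-carbaldehyde | O=Cc1c(O)cc(OCc2ccccc2)c2C=C[C@@]3(CC[C@H]4C[C@@H]3C4(C)C)Oc12
A4 | alternative 2 | 7-(4-methyl-2-oxopentyl)-3,4-dihydro-2H,5H-pyrano[4,3-b]pyran-5-one spiro-linked at C2 to C2' of the pinane | CC(C)CC(=O)CC1=CC2=C(CC[C@@]3(CC[C@H]4C[C@@H]3C4(C)C)O2)C(=O)O1
A5 | alternative 2 | 5,7-dihydroxy-6-(3-methylbutanoyl) spiro[chroman-2,2'-pinane] (identical with 20) | CC(C)CC(=O)c1c(O)cc2c(c1O)CC[C@@]1(CC[C@H]3C[C@@H]1C3(C)C)O2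
A6 | alternative 3 | 4-[2-(2-hydroxy-4,6-bis(methoxymethoxy)phenyl)ethyl]-6,6-dimethylbicyclo[3.1.1]hept-3-en-2-one | COCOc1cc(O)c(CCC2=CC(=O)[C@H]3C[C@@H]2C3(C)C)c(OCOC)c1
A7 | alternative 3 | 5,7-bis(methoxymethoxy) spiro[chroman-2,2'-pinan]-4'-one | COCOc1cc2c(c(OCOC)c1)CC[C@@]1(CC(=O)[C@H]3C[C@@H]1C3(C)C)O2
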